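The readings were computed on assumed constants, and the scatter is random.

At early times Friday's flask and Thursday's flask read alike: 72.7% and 72.7% of starting material after 0.667 min, with 0.84 equiv and 1.7 equiv of scavenger.

common to all: starting material 16 mM; free catalyst 0.83 mol%; impurity 49 µM
- Friday's: coupling partner 4 equiv; scavenger 0.84 equiv; run made earlier
- Thursday's: coupling partner 4 equiv; scavenger 1.7 equiv; run made earlier
- epsilon: coupling partner 4.00 equiv; scavenger 1.50 equiv; time 5.0 min
- eta: coupling partner 4.00 equiv; scavenger 1.00 equiv; time 5.0 min
- alpha: coupling partner 4.00 equiv; scavenger 2.20 equiv; time 5.0 min

| run | time / min | starting material / % | target / % |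
|---|---|---|---|
| Friday's | 0.667 | 72.7 | 26.7 |
| Friday's | 1.33 | 52.6 | 46.9 |
| Friday's | 2.00 | 37.1 | 62.2 |
| Friday's | 3.00 | 21.1 | 78.4 |
| Friday's | 4.00 | 11.3 | 88.4 |
| Friday's | 5.00 | 5.7 | 93.5 |
| Thursday's | 0.417 | 81.1 | 18.7 |
| Thursday's | 0.667 | 72.7 | 27.2 |
| Thursday's | 1.00 | 62.0 | 37.5 |
| Thursday's | 1.33 | 53.1 | 47.1 |
| Thursday's | 2.00 | 37.5 | 62.4 |
| Thursday's | 3.00 | 21.4 | 78.7 |
| Thursday's | 5.00 | 6.1 | 94.0 |

(each reading ± 0.3 percentage points)

- part of the starting material that has reacted at the end, epsilon
- part of the starting material that has reacted at the end, eta
- part of the starting material that has reacted at the end, alpha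
- what raising the equivalents of scavenger from its lowest to its highest value here does to the part of the starting material that has reacted (changes below 5 percentage points count as none) (no change / it falls / it rises)



Ada and Ben both count rounds per catalyst charged (the turnover number): the reacted share divided by the catalyst loading. Friday's flask was charged with 101 rounds of scavenger. This is the scavenger budget, the equivalents of scavenger over the catalyst loading, or the rounds a charge pays at one scavenger per round. The new flasks hold 181 in epsilon, 120 in eta and 265 in alpha.

Ada holds that each round costs one scavenger and that the pace follows what remains of the budget. So she expects eta, whose budget is the thinnest of the new flasks, to end behind alpha, and she answers that the part reacted rises.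

Ben reads the end of the runs. Friday's flask stood at 114 rounds after 5.00 min, past its budget, and Thursday's stood at 113 at that time, alike within the scatter. So for Ben the budget does not set the pace, and each new flask should reach about that count.

I side with Ben on conversion and commit to 93.9% reacted in each new flask. I keep Ada's ledger for the stock of scavenger, which gives 6.10% left in eta.

The forecast stands with Ben at 94%, 94.1% and 93.9%, with no change: “Doubling the scavenger therefore does nothing measurable”.

The simulation gives 94.0% for epsilon, 93.9% for eta and 94.0% for alpha, a change of 0.012 percentage points across the scavenger range: no change.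

    starting material + free catalyst ⇌ catalyst intermediate A (K = 130 /M, k = 250 /M/s)
    coupling partner + catalyst intermediate A → catalyst intermediate B (k = 49.0 /M/s)
    catalyst intermediate B ⇌ released group + catalyst intermediate C (K = 0.00250 M, k = 430 /s)
    catalyst intermediate C → free catalyst + target (k = 40.0 /s)
    coupling partner + released group ⇌ idle adduct, settled at all times (K = 9.90 /M)
    scavenger + released group → scavenged by-product (k = 120 /M/s)
    free catalyst + impurity → spent catalyst (k = 2900 /M/s)

Ben's count stands for conversion in epsilon, eta and alpha, and Ada's ledger comes close for the stock of scavenger in eta. In eta, up to 5.00 min, the round ran while scavenger took up released group, which gave c(scavenged by-product) = 14.9 mM; that pays 112 rounds of the budget of 120, with 6.8% of the scavenger still there and c(released group) = 0.0816 mM. In alpha's neighbour with 10.0 equiv of coupling partner, 98.9% of the starting material reacted by 5.00 min, a count of 119 rounds against the budget of 265, and 55% of the scavenger was left.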